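**Retrosynthetic overview**
1. Target 19 ← acetylation, CH2OH → CHO and carbonyl reductions ← enone keto-aldehyde 13 (C3, C4 and C5 are all relayed from C10).
2. 13 ← electron-transfer reduction and C-methylation of the 2-formyl cyclohexadienone 11 (sets C5, then the C4 quaternary centre).
3. 11 ← phenol 10 by the key step: an enantioselective oxidative dearomatising cation–olefin cyclisation that forms the C9–C10 bond, both ring-B stereocentres and the 7,8-alkene.
4. 10 ← aryl bromide 4 + triene 7 (9-BBN / B-alkyl Suzuki); 4 from 3-bromo-4-methylphenol (ortho-lithiation/formylation), 7 from methyl geranate (SeO2, Wittig).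
5. Ring order: ring A is the aromatic ring from the start; ring B is closed onto it in the key step.

Assumptions: atom labels C1–C20 follow labdane numbering (C3 = C–OAc, C4 = C(CH3)(CHO), C10 = angular C–CH3); methyl geranate is used as the pure 2E isomer; the chiral iodane is used as a single enantiomer, and which antipode delivers 10S must be fixed by experiment (both are available from lactic acid).

**Route**

Step 1
Reactants: 1 3-bromo-4-methylphenol
Product: 2 2-bromo-4-(methoxymethoxy)-1-methylbenzene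
Conditions: MOMCl, i-Pr2NEt, CH2Cl2, 0 °C → rt
Reagents that add atoms: chloromethyl methyl ether, COCCl
Why: O-alkylation of the phenol (acetal formation) installs a robust ortho-directing group; no stereocentre.

Step 2
Reactants: 2 2-bromo-4-(methoxymethoxy)-1-methylbenzene
Product: 4 2-bromo-6-(methoxymethoxy)-3-methylbenzaldehyde, via aryllithium 3 (not isolated)
Conditions: LDA (1.1 equiv), THF, −78 °C; DMF, −78 °C; H2O
Reagents that add atoms: N,N-dimethylformamide, CN(C)C=O
Why: Directed ortho-metalation removes the proton flanked by OMOM and Br (cooperative acidification); at −78 °C the ortho-bromo aryllithium does not eliminate to the aryne and is formylated by DMF.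

Step 3
Reactants: 5 methyl (2E)-3,7-dimethylocta-2,6-dienoate
Product: 6 methyl (2E,6E)-3,7-dimethyl-8-oxoocta-2,6-dienoate
Conditions: SeO2 (1.1 equiv), 1,4-dioxane, 80 °C
Reagents that add atoms: selenium dioxide, O=[Se]=O
Why: Riley allylic oxidation (ene reaction then [2,3]-shift) attacks the (E)-methyl of the electron-rich trisubstituted alkene and at 80 °C runs on to the (E)-enal; the enoate alkene is deactivated.

Step 4
Reactants: 6 methyl (2E,6E)-3,7-dimethyl-8-oxoocta-2,6-dienoate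
Product: 7 methyl (2E,6E)-3,7-dimethylnona-2,6,8-trienoate
Conditions: Ph3PCH3Br, KOt-Bu, THF, 0 °C → rt
Reagents that add atoms: methyltriphenylphosphonium bromide, C[P+](c1ccccc1)(c1ccccc1)c1ccccc1.[Br-]
Why: Wittig methylenation; the non-stabilised ylide adds 1,2 to the enal, the ester is untouched and both E alkenes are preserved.

Step 5
Reactants: 4 2-bromo-6-(methoxymethoxy)-3-methylbenzaldehyde; 7 methyl (2E,6E)-3,7-dimethylnona-2,6,8-trienoate
Product: 10 methyl (2E,6E)-9-(2-formyl-3-hydroxy-6-methylphenyl)-3,7-dimethylnona-2,6-dienoate, via alkylborane 8 (not isolated), via MOM-protected coupling product 9 (not isolated)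
Conditions: 7 (1.2 equiv), 9-BBN (1.15 equiv B–H), THF, 0 °C → rt; then 4, Pd(OAc)2/SPhos (5/10 mol %), aq K3PO4, 65 °C; work-up; crude 9, HCl (cat., from AcCl), MeOH, 40 °C
Reagents that add atoms: none
Why: 9-BBN hydroborates only the monosubstituted alkene (anti-Markovnikov); B-alkyl Suzuki–Miyaura coupling with the di-ortho-substituted bromide is enabled by SPhos (no B–H is left to touch CHO); acid-catalysed transacetalisation then frees the phenol.

Step 6
Reactants: 10 methyl (2E,6E)-9-(2-formyl-3-hydroxy-6-methylphenyl)-3,7-dimethylnona-2,6-dienoate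
Product: 11 methyl (2E)-5-[(1R,8aS)-5-formyl-2,8a-dimethyl-6-oxo-1,4,6,8a-tetrahydronaphthalen-1-yl]-3-methylpent-2-enoate
Conditions: pre-formed chiral iodane ArI*(OAc)2 [2,6-bis(1-(mesitylamino)-1-oxopropan-2-yloxy)phenyl-λ3-iodanediyl diacetate] (1.2 equiv; the antipode that gives the 10S product), CH2Cl2/HFIP 10:1, −40 → −20 °C
Reagents that add atoms: none
Why: Proposed new method: ligand exchange gives an O-bound aryloxy-λ3-iodane; while the chiral iodane still shields one face (associative SN2′-type attack, as in Kita/Ishihara asymmetric spirolactonisation) C9 of the E-trisubstituted alkene adds to the para carbon C10 through a chair 6-endo transition state, the E geometry placing the side chain equatorial and cis to the angular methyl (9R,10S); the tertiary C8 cation loses H-7 to give the endocyclic alkene (kinetic E1, as pseudoionone → α-ionone) and ortho attack is blocked by CHO; closest known chemistry is the hypervalent-iodine "oxidative Prins"/polyene cyclisation of phenols (aromatic-ring umpolung) and enantioselective iodane dearomatisation.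

Step 7
Reactants: 11 methyl (2E)-5-[(1R,8aS)-5-formyl-2,8a-dimethyl-6-oxo-1,4,6,8a-tetrahydronaphthalen-1-yl]-3-methylpent-2-enoate
Product: 13 methyl (2E)-5-[(1R,4aS,5R,8aS)-5-formyl-2,5,8a-trimethyl-6-oxo-1,4,4a,5,6,8a-hexahydronaphthalen-1-yl]-3-methylpent-2-enoate, via hydroxymethylene ketone 12 (not isolated)
Conditions: SmI2 (2.2 equiv), MeOH, THF, −78 °C; work-up; crude 12, MeI, K2CO3, acetone, rt
Reagents that add atoms: iodomethane, CI
Why: Dissolving-metal-type (Stork) conjugate reduction of the doubly activated C4=C5 bond, with axial protonation of the C5 carbanion anti to the angular methyl giving the trans fusion (5S) and the electron-richer enoate left alone; the formyl-activated enolate is then C-methylated from the face opposite the 1,3-related angular methyl, so CHO ends axial and cis to C10–CH3 (4R).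

Step 8
Reactants: 13 methyl (2E)-5-[(1R,4aS,5R,8aS)-5-formyl-2,5,8a-trimethyl-6-oxo-1,4,4a,5,6,8a-hexahydronaphthalen-1-yl]-3-methylpent-2-enoate
Product: 16 (2E)-5-[(1R,4aS,5R,6S,8aS)-6-hydroxy-5-(hydroxymethyl)-2,5,8a-trimethyl-1,4,4a,5,6,7,8,8a-octahydronaphthalen-1-yl]-3-methylpent-2-enoic acid, via keto alcohol 14 (not isolated), via diol methyl ester 15 (not isolated)
Conditions: L-Selectride (3.5 equiv), THF, −78 °C; t-BuOH, −78 → −20 °C; then aq LiOH, MeOH, 50 °C; HCl to pH 3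
Reagents that add atoms: lithium hydroxide, [Li+].[OH-]
Why: Selectride reduces the aldehyde and adds 1,4 to the γ,γ-disubstituted enone (Ganem-type conjugate reduction; the enolate protects against retro-aldol until t-BuOH protonates it); the bulky hydride then attacks the C3 ketone equatorially to give the axial 3S alcohol (as with 4,4-dimethyl-3-ketones), and hydroxide saponifies only the unhindered methyl enoate.

Step 9
Reactants: 16 (2E)-5-[(1R,4aS,5R,6S,8aS)-6-hydroxy-5-(hydroxymethyl)-2,5,8a-trimethyl-1,4,4a,5,6,7,8,8a-octahydronaphthalen-1-yl]-3-methylpent-2-enoic acid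
Product: 17 (2E)-5-[(1R,4aS,5S,6S,8aS)-5-formyl-6-hydroxy-2,5,8a-trimethyl-1,4,4a,5,6,7,8,8a-octahydronaphthalen-1-yl]-3-methylpent-2-enoic acid
Conditions: TEMPO (10 mol %), PhI(OAc)2 (1.1 equiv), CH2Cl2, rt
Reagents that add atoms: none
Why: TEMPO/PhI(OAc)2 (Piancatelli–Margarita) oxidises the primary alcohol far faster than the hindered axial secondary one and stops at the aldehyde without water; no centre is touched (C4 changes from R to S only through CIP priorities).

Step 10
Reactants: 17 (2E)-5-[(1R,4aS,5S,6S,8aS)-5-formyl-6-hydroxy-2,5,8a-trimethyl-1,4,4a,5,6,7,8,8a-octahydronaphthalen-1-yl]-3-methylpent-2-enoic acid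
Product: 19 (2E)-5-[(1R,4aS,5S,6S,8aS)-6-acetoxy-5-formyl-2,5,8a-trimethyl-1,4,4a,5,6,7,8,8a-octahydronaphthalen-1-yl]-3-methylpent-2-enoic acid, via mixed anhydride 18 (not isolated)
Conditions: Ac2O, pyridine, DMAP (cat.), CH2Cl2, rt; then H2O/THF, rt
Reagents that add atoms: acetic anhydride, CC(=O)OC(C)=O
Why: DMAP-catalysed acylation of the axial alcohol with retention; the acid is transiently a mixed anhydride that water hydrolyses, and the quaternary C4 rules out β-elimination of the acetate.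

**Compound list**
1 | 3-bromo-4-methylphenol | Cc1ccc(O)cc1Br | starting material
2 | 2-bromo-4-(methoxymethoxy)-1-methylbenzene | Cc1ccc(OCOC)cc1Br | intermediate
3 | [2-bromo-6-(methoxymethoxy)-3-methylphenyl]lithium | Cc1ccc(OCOC)c([Li])c1Br | intermediate
4 | 2-bromo-6-(methoxymethoxy)-3-methylbenzaldehyde | Cc1ccc(OCOC)c(C=O)c1Br | intermediate
5 | methyl (2E)-3,7-dimethylocta-2,6-dienoate (methyl geranate) | CC(C)=CCC/C(C)=C/C(=O)OC | starting material
6 | methyl (2E,6E)-3,7-dimethyl-8-oxoocta-2,6-dienoate | O=C/C(C)=C/CC/C(C)=C/C(=O)OC | intermediate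
7 | methyl (2E,6E)-3,7-dimethylnona-2,6,8-trienoate | C=C/C(C)=C/CC/C(C)=C/C(=O)OC | intermediate
8 | methyl (2E,6E)-9-(9-borabicyclo[3.3.1]nonan-9-yl)-3,7-dimethylnona-2,6-dienoate | COC(=O)/C=C(C)/CC/C=C(C)/CCB1C2CCCC1CCC2 | intermediate
9 | methyl (2E,6E)-9-[2-formyl-3-(methoxymethoxy)-6-methylphenyl]-3,7-dimethylnona-2,6-dienoate | O=Cc1c(OCOC)ccc(C)c1CC/C(C)=C/CC/C(C)=C/C(=O)OC | intermediate
10 | methyl (2E,6E)-9-(2-formyl-3-hydroxy-6-methylphenyl)-3,7-dimethylnona-2,6-dienoate | O=Cc1c(O)ccc(C)c1CC/C(C)=C/CC/C(C)=C/C(=O)OC | intermediate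
11 | methyl (2E)-5-[(1R,8aS)-5-formyl-2,8a-dimethyl-6-oxo-1,4,6,8a-tetrahydronaphthalen-1-yl]-3-methylpent-2-enoate | O=C1C=C[C@@]2(C)[C@H](CC/C(C)=C/C(=O)OC)C(C)=CCC2=C1C=O | intermediate
12 | methyl (2E)-5-[(1R,4aS,8aS)-5-(hydroxymethylidene)-2,8a-dimethyl-6-oxo-1,4,4a,5,6,8a-hexahydronaphthalen-1-yl]-3-methylpent-2-enoate | O=C1C=C[C@@]2(C)[C@H](CC/C(C)=C/C(=O)OC)C(C)=CC[C@@H]2C1=CO | intermediate
13 | methyl (2E)-5-[(1R,4aS,5R,8aS)-5-formyl-2,5,8a-trimethyl-6-oxo-1,4,4a,5,6,8a-hexahydronaphthalen-1-yl]-3-methylpent-2-enoate | O=C1C=C[C@@]2(C)[C@H](CC/C(C)=C/C(=O)OC)C(C)=CC[C@@H]2[C@]1(C)C=O | intermediate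
14 | methyl (2E)-5-[(1R,4aS,5R,8aS)-5-(hydroxymethyl)-2,5,8a-trimethyl-6-oxo-1,4,4a,5,6,7,8,8a-octahydronaphthalen-1-yl]-3-methylpent-2-enoate | O=C1CC[C@@]2(C)[C@H](CC/C(C)=C/C(=O)OC)C(C)=CC[C@@H]2[C@]1(C)CO | intermediate
15 | methyl (2E)-5-[(1R,4aS,5R,6S,8aS)-6-hydroxy-5-(hydroxymethyl)-2,5,8a-trimethyl-1,4,4a,5,6,7,8,8a-octahydronaphthalen-1-yl]-3-methylpent-2-enoate | O[C@H]1CC[C@@]2(C)[C@H](CC/C(C)=C/C(=O)OC)C(C)=CC[C@@H]2[C@]1(C)CO | intermediate
16 | (2E)-5-[(1R,4aS,5R,6S,8aS)-6-hydroxy-5-(hydroxymethyl)-2,5,8a-trimethyl-1,4,4a,5,6,7,8,8a-octahydronaphthalen-1-yl]-3-methylpent-2-enoic acid | O[C@H]1CC[C@@]2(C)[C@H](CC/C(C)=C/C(=O)O)C(C)=CC[C@@H]2[C@]1(C)CO | intermediate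
17 | (2E)-5-[(1R,4aS,5S,6S,8aS)-5-formyl-6-hydroxy-2,5,8a-trimethyl-1,4,4a,5,6,7,8,8a-octahydronaphthalen-1-yl]-3-methylpent-2-enoic acid | O[C@H]1CC[C@@]2(C)[C@H](CC/C(C)=C/C(=O)O)C(C)=CC[C@@H]2[C@]1(C)C=O | intermediate
18 | acetic (2E)-5-[(1R,4aS,5S,6S,8aS)-6-acetoxy-5-formyl-2,5,8a-trimethyl-1,4,4a,5,6,7,8,8a-octahydronaphthalen-1-yl]-3-methylpent-2-enoic anhydride | CC(=O)O[C@H]1CC[C@@]2(C)[C@H](CC/C(C)=C/C(=O)OC(C)=O)C(C)=CC[C@@H]2[C@]1(C)C=O | intermediate
19 | (2E)-5-[(1R,4aS,5S,6S,8aS)-6-acetoxy-5-formyl-2,5,8a-trimethyl-1,4,4a,5,6,7,8,8a-octahydronaphthalen-1-yl]-3-methylpent-2-enoic acid (labdane numbering 3S,4S,5S,9R,10S) | CC(=O)O[C@H]1CC[C@@]2(C)[C@H](CC/C(C)=C/C(=O)O)C(C)=CC[C@@H]2[C@]1(C)C=O | target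

**Step count**
Total: 10 steps. Longest linear sequence: 8 steps (1 → 2 → 5 → 6 → 7 → 8 → 9 → 10; the geranate branch 3 → 4 → 5 → … is equally long).

**Three steps most likely to fail, with fallbacks**

Step 6 is the weakest point. Face selection at the para carbon by an O-bound chiral iodane has no direct precedent, and the E1 termination may also give some exocyclic 8(17)-alkene. Fallback: set out from 10 and cyclise with achiral PhI(OAc)2 in HFIP, which gives racemic 11, that is 11 together with methyl (2E)-5-[(1S,8aR)-5-formyl-2,8a-dimethyl-6-oxo-1,4,6,8a-tetrahydronaphthalen-1-yl]-3-methylpent-2-enoate F1. Run step 7 on the racemate; this also forms the enantiomeric hydroxymethylene ketone methyl (2E)-5-[(1S,4aR,8aR)-5-(hydroxymethylidene)-2,8a-dimethyl-6-oxo-1,4,4a,5,6,8a-hexahydronaphthalen-1-yl]-3-methylpent-2-enoate F2 and the enantiomeric keto-aldehyde methyl (2E)-5-[(1S,4aR,5S,8aR)-5-formyl-2,5,8a-trimethyl-6-oxo-1,4,4a,5,6,8a-hexahydronaphthalen-1-yl]-3-methylpent-2-enoate F3. Separate 13 from F3 by preparative chiral SFC and rejoin the route at 13. Reagent-controlled induction is thereby replaced by resolution.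

Step 7 is the second risk. Electron transfer into the cross-conjugated system could protonate C1 instead of C5, or give some cis fusion. Fallback: set out from 11 and first hydrogenate only the disubstituted C1=C2 bond (H2, (Ph3P)3RhCl) to the classical octalone methyl (2E)-5-[(1R,8aS)-5-formyl-2,8a-dimethyl-6-oxo-1,4,6,7,8,8a-hexahydronaphthalen-1-yl]-3-methylpent-2-enoate F4. Electron-transfer reduction (SmI2/MeOH or Zn/AcOH) then follows textbook 10-methyl-Δ4-3-ketone behaviour and gives methyl (2E)-5-[(1R,4aS,8aS)-5-(hydroxymethylidene)-2,8a-dimethyl-6-oxo-1,4,4a,5,6,7,8,8a-octahydronaphthalen-1-yl]-3-methylpent-2-enoate F5. C-methylation gives methyl (2E)-5-[(1R,4aS,5R,8aS)-5-formyl-2,5,8a-trimethyl-6-oxo-1,4,4a,5,6,7,8,8a-octahydronaphthalen-1-yl]-3-methylpent-2-enoate F6. F6 enters step 8, where only carbonyl reductions remain, and rejoins the route at 14.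

Step 8 is the third risk. The one-flask cascade could suffer 1,2-attack on the enone or retro-aldol loss of formaldehyde from the keto alkoxide. Fallback: set out from 13 and reduce only the aldehyde (NaBH4, 1 equiv, MeOH, −78 °C) to the enone alcohol methyl (2E)-5-[(1R,4aS,5R,8aS)-5-(hydroxymethyl)-2,5,8a-trimethyl-6-oxo-1,4,4a,5,6,8a-hexahydronaphthalen-1-yl]-3-methylpent-2-enoate F7. Saturate C1=C2 by homogeneous hydrogenation ((Ph3P)3RhCl, H2), which gives 14 as an isolated compound, where the route is rejoined. The ketone reduction (L-Selectride) to 15 and the saponification to 16 are then run as separate operations.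

**Further compounds**
F1 | step 6 | methyl (2E)-5-[(1S,8aR)-5-formyl-2,8a-dimethyl-6-oxo-1,4,6,8a-tetrahydronaphthalen-1-yl]-3-methylpent-2-enoate | O=C1C=C[C@]2(C)[C@@H](CC/C(C)=C/C(=O)OC)C(C)=CCC2=C1C=O
F2 | step 6 | methyl (2E)-5-[(1S,4aR,8aR)-5-(hydroxymethylidene)-2,8a-dimethyl-6-oxo-1,4,4a,5,6,8a-hexahydronaphthalen-1-yl]-3-methylpent-2-enoate | O=C1C=C[C@]2(C)[C@@H](CC/C(C)=C/C(=O)OC)C(C)=CC[C@H]2C1=CO
F3 | step 6 | methyl (2E)-5-[(1S,4aR,5S,8aR)-5-formyl-2,5,8a-trimethyl-6-oxo-1,4,4a,5,6,8a-hexahydronaphthalen-1-yl]-3-methylpent-2-enoate | O=C1C=C[C@]2(C)[C@@H](CC/C(C)=C/C(=O)OC)C(C)=CC[C@H]2[C@@]1(C)C=O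
F4 | step 7 | methyl (2E)-5-[(1R,8aS)-5-formyl-2,8a-dimethyl-6-oxo-1,4,6,7,8,8a-hexahydronaphthalen-1-yl]-3-methylpent-2-enoate | O=C1CC[C@@]2(C)[C@H](CC/C(C)=C/C(=O)OC)C(C)=CCC2=C1C=O
F5 | step 7 | methyl (2E)-5-[(1R,4aS,8aS)-5-(hydroxymethylidene)-2,8a-dimethyl-6-oxo-1,4,4a,5,6,7,8,8a-octahydronaphthalen-1-yl]-3-methylpent-2-enoate | O=C1CC[C@@]2(C)[C@H](CC/C(C)=C/C(=O)OC)C(C)=CC[C@@H]2C1=CO
F6 | step 7 | methyl (2E)-5-[(1R,4aS,5R,8aS)-5-formyl-2,5,8a-trimethyl-6-oxo-1,4,4a,5,6,7,8,8a-octahydronaphthalen-1-yl]-3-methylpent-2-enoate | O=C1CC[C@@]2(C)[C@H](CC/C(C)=C/C(=O)OC)C(C)=CC[C@@H]2[C@]1(C)C=O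
F7 | step 8 | methyl (2E)-5-[(1R,4aS,5R,8aS)-5-(hydroxymethyl)-2,5,8a-trimethyl-6-oxo-1,4,4a,5,6,8a-hexahydronaphthalen-1-yl]-3-methylpent-2-enoate | O=C1C=C[C@@]2(C)[C@H](CC/C(C)=C/C(=O)OC)C(C)=CC[C@@H]2[C@]1(C)CO
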